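**Retrosynthetic overview**

1. The target is an eudesmane: ring A = C1–C5/C10, ring B = C5–C10. The C3 propionate, the C8 acetate and the C11(=C13)–C12O2Me acrylate are traced back to a Δ4-3-ketone carrying a C8 hydroxyl and a C7 isopropenyl group.
2. Key disconnection: ring A is opened at C4=C5 (aldol-condensation retron) and at C1–C10 (Michael retron), which leaves a ring-B cyclohexanone and ethyl vinyl ketone.
3. Enabling feature: at the ketone level C3=O and C5=O are 1,5-related through C2–C1–C10, C10 is the fully substituted α-carbon of C5, and C4 is the enolisable CH(CH3) α-carbon of C3. One Michael/aldol-condensation sequence can therefore form C1–C10 and then close ring A at C4=C5, setting C10 and the tetrasubstituted olefin that carries C15.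
4. Ring B with C7 and C8 comes from (R)-carvone: vinylogous Rubottom γ-hydroxylation, Mitsunobu inversion to the cis C7/C8 pattern, conjugate reduction.
5. Ring order: ring B from the chiral pool, ring A in the key step. C10 is set by (R)-1-phenylethylamine reinforced by the axial C8 ester, and C3 last, from the C10-controlled enone reduction.

Key step: step 5

Remark: bicyclic compounds are described with eudesmane numbering; ketone 6 is carried as a mixture at its α-methyl carbon, which is planarised again in step 5.

**Route**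

Step 1
Reactants: 1 (R)-(−)-carvone
Product: 2 (S)-tert-butyl(dimethyl){[2-methyl-5-(prop-1-en-2-yl)cyclohexa-1,3-dien-1-yl]oxy}silane
Conditions: KHMDS (0.95 equiv), THF, −78 → 0 °C; TBSCl, DMPU, −78 °C → rt
Reagents that add atoms: tert-butyldimethylsilyl chloride, CC(C)(C)[Si](C)(C)Cl
Why: Thermodynamic (extended) dienolate formation and O-silylation: with slightly less than one equivalent of base the enolates should equilibrate by proton transfer to the fully conjugated γ-deprotonated dienolate, whose O-silylation gives the linear 1-silyloxy-1,3-diene, the carvone stereocentre being untouched.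

Step 2
Reactants: 2 silyl dienol ether
Product: 3 (4S,5R)-4-hydroxy-2-methyl-5-(prop-1-en-2-yl)cyclohex-2-en-1-one (trans)
Conditions: mCPBA (1.05 equiv), NaHCO3, CH2Cl2, −40 → 0 °C; then 48% aq. HF, MeCN, 0 °C
Reagents that add atoms: 3-chloroperbenzoic acid, OOC(=O)c1cccc(Cl)c1
Why: Vinylogous Rubottom oxidation: the peracid should epoxidise the electron-rich terminal C3=C4 bond of the silyloxydiene on the face anti to the adjacent isopropenyl group (the 1,1-disubstituted side-chain olefin is far less nucleophilic), and collapse of the epoxide with loss of silicon gives the trans γ-hydroxy enone, which sets C4 as S.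

Step 3
Reactants: 3 trans-4-hydroxycarvone
Product: 4 (1R,6R)-3-methyl-4-oxo-6-(prop-1-en-2-yl)cyclohex-2-en-1-yl acetate (cis)
Conditions: AcOH, PPh3, DIAD, THF, 0 °C → rt
Reagents that add atoms: acetic acid, CC(=O)O
Why: Mitsunobu reaction: acetate displaces the allylic oxyphosphonium in an SN2 process with inversion at the carbinol carbon (the same equatorial-to-axial inversion next to an isopropyl-type group is classical for menthol), which gives the cis relationship that becomes the cis C7/C8 pattern of the target.

Step 4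
Reactants: 4 cis-4-acetoxycarvone
Product: 6 (1R,2R,5RS)-5-methyl-4-oxo-2-(prop-1-en-2-yl)cyclohexyl acetate, via silyl enol ether 5 (not isolated)
Conditions: [(Ph3P)CuH]6 (5 mol %), PhMe2SiH (1.5 equiv), toluene, rt; then 1 M HCl, THF, 0 °C
Reagents that add atoms: none
Why: Stryker-type CuH-catalysed conjugate reduction: hydride is delivered only to the β-carbon of the enone, leaving the isopropenyl group and the acetate untouched, and hydrolysis of silyl enol ether 5 gives the ketone as a mixture at the new α-methyl centre, which is irrelevant because this carbon is planarised again in step 5.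

Step 5
Reactants: 6 cis-4-acetoxydihydrocarvone; 7 (R)-(+)-1-phenylethylamine; 8 ethyl vinyl ketone (pent-1-en-3-one)
Product: 13 8β-hydroxy-α-cyperone [(4aR,6R,7R)-6-hydroxy-1,4a-dimethyl-7-(prop-1-en-2-yl)-4,4a,5,6,7,8-hexahydronaphthalen-2(3H)-one], via imine 9 (not isolated), via alkylated imine 10 (not isolated), via diketone 11 (not isolated), via ketol 12 (not isolated)
Conditions: 7 (1.1 equiv), p-TsOH (cat.), toluene, reflux, Dean–Stark; then 8 (1.5 equiv), THF, 40 °C; then 10% aq. AcOH, rt, extraction; then NaOMe (0.5 equiv), MeOH, rt → 50 °C (telescoped, nothing purified before 13)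
Reagents that add atoms: none
Why: Auxiliary-directed Robinson annulation (imine/secondary-enamine Michael addition followed by aldol condensation), whose closest precedent is the conversion of dihydrocarvone and ethyl vinyl ketone into α-cyperone: imine 9 tautomerises to the more substituted secondary enamine (C5=C10), which adds to 8 through a compact aza-ene-like transition state with N–H transfer to give 10, hydrolysis frees diketone 11, and methoxide then generates the C4 enolate of the C3 ketone, which attacks the C5 carbonyl (ketol 12) and loses water to the conjugated tetrasubstituted C4=C5 enone while the C8 acetate is methanolysed. Ring A is closed by a 6-(enolendo)-exo-trig aldol addition followed by E1cB dehydration. The only new stereocentre, C10, is set in the Michael step: the (R)-phenylethyl group shields the β face of the enamine and the axial C8 acetoxy group, syn-axial to a β approach at C10, should reinforce this, so that C1 enters on the α face and the methyl becomes β (10R). The step needs regioselectivity for C10 over C6 in the Michael addition, secured by reaction through the more substituted enamine tautomer, and for the C4-to-C5 aldol mode over the bridged C6-to-C3 mode, secured because only the former can dehydrate irreversibly to a conjugated enone under equilibrating base. C7 and C8 are not α to a carbonyl and should keep the carvone-derived configuration.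

Step 6
Reactants: 13 8β-hydroxy-α-cyperone
Product: 14 (7R,8R,10R)-8-acetoxyeudesma-4,11-dien-3-one
Conditions: Ac2O, DMAP, pyridine, CH2Cl2, rt
Reagents that add atoms: acetic anhydride, CC(=O)OC(C)=O
Why: DMAP-catalysed acylation of the axial C8 alcohol installs the acetate of the target with retention at C8.

Step 7
Reactants: 14 8β-acetoxy enone
Product: 15 (7R,8R,10R)-8-acetoxy-12-hydroxyeudesma-4,11(13)-dien-3-one
Conditions: SeO2 (0.5 equiv), t-BuOOH (2 equiv), CH2Cl2, 0 °C → rt
Reagents that add atoms: selenium dioxide, O=[Se]=O; tert-butyl hydroperoxide, CC(C)(C)OO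
Why: Selenium dioxide allylic oxidation (ene reaction then [2,3]-sigmatropic shift) with tert-butyl hydroperoxide as terminal oxidant: only the isopropenyl group is an electron-rich olefin (the ring olefin is deactivated as an enone), so its methyl group should be hydroxylated with the double bond ending as C11=C13, and no stereocentre is touched.

Step 8
Reactants: 15 allylic alcohol
Product: 16 (7R,8R,10R)-8-acetoxy-3-oxoeudesma-4,11(13)-dien-12-oic acid
Conditions: TEMPO (cat.), NaClO2, NaOCl (cat.), MeCN/phosphate buffer pH 6.7, 35 °C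
Reagents that add atoms: sodium chlorite, [Na+].[O-]Cl=O
Why: TEMPO/chlorite oxidation (Zhao modification of the Anelli oxidation) takes the allylic alcohol, and any enal carried over from step 7, to the acrylic acid under near-neutral buffered conditions that spare the acetate and the enone.

Step 9
Reactants: 16 acrylic acid
Product: 17 methyl (7R,8R,10R)-8-acetoxy-3-oxoeudesma-4,11(13)-dien-12-oate
Conditions: MeI, K2CO3, DMF, rt
Reagents that add atoms: iodomethane, CI
Why: SN2 O-alkylation of the potassium carboxylate with iodomethane gives the methyl ester without the cycloaddition risk that a diazoalkane poses to an acrylate and without touching the acetate.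

Step 10
Reactants: 17 keto ester
Product: 18 methyl (3S,7R,8R,10R)-8-acetoxy-3-hydroxyeudesma-4,11(13)-dien-12-oate
Conditions: NaBH4, CeCl3·7H2O, MeOH, −78 → −40 °C
Reagents that add atoms: none
Why: Luche reduction: cerium-mediated 1,2-reduction of the enone with hydride entering axially on the α face, anti to the angular C10 methyl, should give the pseudo-equatorial 3β-alcohol (3S), the acrylate and both esters being inert at low temperature.

Step 11
Reactants: 18 allylic alcohol
Product: 19 methyl (3S,7R,8R,10R)-8-acetoxy-3-(propanoyloxy)eudesma-4,11(13)-dien-12-oate (target)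
Conditions: (EtCO)2O, Et3N, DMAP (cat.), CH2Cl2, 0 °C → rt
Reagents that add atoms: propanoic anhydride, CCC(=O)OC(=O)CC
Why: DMAP-catalysed acylation of the allylic 3β-alcohol with propanoic anhydride gives the target with retention at C3.

**Compound list**

1 | (R)-(−)-carvone | C=C(C)[C@H]1CC(=O)C(C)=CC1 | starting material
2 | (S)-tert-butyl(dimethyl){[2-methyl-5-(prop-1-en-2-yl)cyclohexa-1,3-dien-1-yl]oxy}silane | C=C(C)[C@H]1CC(O[Si](C)(C)C(C)(C)C)=C(C)C=C1 | intermediate
3 | (4S,5R)-4-hydroxy-2-methyl-5-(prop-1-en-2-yl)cyclohex-2-en-1-one | C=C(C)[C@H]1CC(=O)C(C)=C[C@@H]1O | intermediate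
4 | (1R,6R)-3-methyl-4-oxo-6-(prop-1-en-2-yl)cyclohex-2-en-1-yl acetate | C=C(C)[C@H]1CC(=O)C(C)=C[C@H]1OC(C)=O | intermediate
5 | (1R,6R)-4-{[dimethyl(phenyl)silyl]oxy}-3-methyl-6-(prop-1-en-2-yl)cyclohex-3-en-1-yl acetate | C=C(C)[C@H]1CC(O[Si](C)(C)c2ccccc2)=C(C)C[C@H]1OC(C)=O | intermediate
6 | (1R,2R,5RS)-5-methyl-4-oxo-2-(prop-1-en-2-yl)cyclohexyl acetate | C=C(C)[C@H]1CC(=O)C(C)C[C@H]1OC(C)=O | intermediate
7 | (R)-(+)-1-phenylethylamine | C[C@@H](N)c1ccccc1 | starting material
8 | ethyl vinyl ketone (pent-1-en-3-one) | C=CC(=O)CC | starting material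
9 | (1R,2R,5RS)-5-methyl-4-{[(1R)-1-phenylethyl]imino}-2-(prop-1-en-2-yl)cyclohexyl acetate | C=C(C)[C@H]1CC(=N[C@H](C)c2ccccc2)C(C)C[C@H]1OC(C)=O | intermediate
10 | (1R,2R,5R)-5-methyl-5-(3-oxopentyl)-4-{[(1R)-1-phenylethyl]imino}-2-(prop-1-en-2-yl)cyclohexyl acetate | C=C(C)[C@H]1CC(=N[C@H](C)c2ccccc2)[C@](C)(CCC(=O)CC)C[C@H]1OC(C)=O | intermediate
11 | (1R,2R,5R)-5-methyl-4-oxo-5-(3-oxopentyl)-2-(prop-1-en-2-yl)cyclohexyl acetate | C=C(C)[C@H]1CC(=O)[C@](C)(CCC(=O)CC)C[C@H]1OC(C)=O | intermediate
12 | (4aR,6R,7R)-6,8a-dihydroxy-1,4a-dimethyl-7-(prop-1-en-2-yl)octahydronaphthalen-2(1H)-one (C1 and C8a not defined) | C=C(C)[C@H]1CC2(O)C(C)C(=O)CC[C@]2(C)C[C@H]1O | intermediate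
13 | (4aR,6R,7R)-6-hydroxy-1,4a-dimethyl-7-(prop-1-en-2-yl)-4,4a,5,6,7,8-hexahydronaphthalen-2(3H)-one (8β-hydroxy-α-cyperone) | C=C(C)[C@H]1CC2=C(C)C(=O)CC[C@]2(C)C[C@H]1O | intermediate
14 | (7R,8R,10R)-8-acetoxyeudesma-4,11-dien-3-one | C=C(C)[C@H]1CC2=C(C)C(=O)CC[C@]2(C)C[C@H]1OC(C)=O | intermediate
15 | (7R,8R,10R)-8-acetoxy-12-hydroxyeudesma-4,11(13)-dien-3-one | C=C(CO)[C@H]1CC2=C(C)C(=O)CC[C@]2(C)C[C@H]1OC(C)=O | intermediate
16 | (7R,8R,10R)-8-acetoxy-3-oxoeudesma-4,11(13)-dien-12-oic acid | C=C(C(=O)O)[C@H]1CC2=C(C)C(=O)CC[C@]2(C)C[C@H]1OC(C)=O | intermediate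
17 | methyl (7R,8R,10R)-8-acetoxy-3-oxoeudesma-4,11(13)-dien-12-oate | C=C(C(=O)OC)[C@H]1CC2=C(C)C(=O)CC[C@]2(C)C[C@H]1OC(C)=O | intermediate
18 | methyl (3S,7R,8R,10R)-8-acetoxy-3-hydroxyeudesma-4,11(13)-dien-12-oate | C=C(C(=O)OC)[C@H]1CC2=C(C)[C@@H](O)CC[C@]2(C)C[C@H]1OC(C)=O | intermediate
19 | methyl (3S,7R,8R,10R)-8-acetoxy-3-(propanoyloxy)eudesma-4,11(13)-dien-12-oate (CNP0198123.1) | C=C(C(=O)OC)[C@H]1CC2=C(C)[C@@H](OC(=O)CC)CC[C@]2(C)C[C@H]1OC(C)=O | target

**Step count and risks**

Total step count: 11. Longest linear sequence: 11 steps, from (R)-carvone (1).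

Steps most likely to fail:

Step 3 (Mitsunobu inversion). The activated allylic alcohol may eliminate towards a cross-conjugated dienone that aromatises, or inversion may be incomplete at the carbinol flanked by the isopropenyl-bearing carbon. The fallback moves the inversion to C8 of the bicycle, where hydride delivery is controlled by the angular methyl instead of an SN2 displacement. Setting out from 3, conjugate reduction with L-Selectride (2.2 equiv, THF, −78 °C) should give (4S,5R)-4-hydroxy-2-methyl-5-(prop-1-en-2-yl)cyclohexan-1-one F1. The annulation of step 5 is then run on F1 with 7 and 8 (auxiliary control alone, as in the dihydrocarvone case) through the imine F2, the alkylated imine F3, the diketone F4 and the ketol F5 to 8α-hydroxy-α-cyperone F6. Dess–Martin oxidation (NaHCO3, CH2Cl2) gives the 3,8-dione F7. NaBH4 (MeOH, −40 °C) should then reduce only the saturated C8 ketone from the α face, anti to the axial C10 methyl, which returns to the route at 13.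

Step 5 (key annulation). The hindered secondary enamine may add sluggishly, the acetate may suffer aminolysis during imine formation, or the facial selectivity at C10 may be insufficient. The fallback makes the C1–C10 bond by a Lewis-acid-mediated Mukaiyama–Michael addition under substrate control. Setting out from 5 (the regiodefined silyl enol ether of step 4, taken on without hydrolysis), treatment with 8 and TiCl4 (CH2Cl2, −78 °C, aqueous work-up) should give diketone 11 directly, the axial C8 acetoxy group directing 8 to the α face of C10. No new compound is formed; the route is rejoined at 11, which is cyclised with NaOMe/MeOH as in step 5.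

Step 7 (allylic oxidation). Oxidation may compete at the tertiary allylic C7–H, or over-oxidation may lower the site selectivity. The fallback replaces the selenium ene/[2,3] pathway by electrophilic ene-type chlorination followed by oxidation-level adjustment. Setting out from 14, hypochlorous acid (Ca(OCl)2, CO2, CH2Cl2/H2O, 0 °C) should give (7R,8R,10R)-8-acetoxy-12-chloroeudesma-4,11(13)-dien-3-one F8. Ganem oxidation (N-methylmorpholine N-oxide, NaHCO3, MeCN, 40 °C) gives (7R,8R,10R)-8-acetoxy-3-oxoeudesma-4,11(13)-dien-12-al F9. Pinnick oxidation (NaClO2, NaH2PO4, 2-methyl-2-butene, t-BuOH/H2O) returns to the route at 16.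

Further compounds
F1 | step 3 | (4S,5R)-4-hydroxy-2-methyl-5-(prop-1-en-2-yl)cyclohexan-1-one (mixture at C2) | C=C(C)[C@H]1CC(=O)C(C)C[C@@H]1O
F2 | step 3 | (4S,5R)-2-methyl-1-{[(1R)-1-phenylethyl]imino}-5-(prop-1-en-2-yl)cyclohexan-4-ol | C=C(C)[C@H]1CC(=N[C@H](C)c2ccccc2)C(C)C[C@@H]1O
F3 | step 3 | 1-[(1R,4R,5S)-5-hydroxy-1-methyl-2-{[(1R)-1-phenylethyl]imino}-4-(prop-1-en-2-yl)cyclohexyl]pentan-3-one | C=C(C)[C@H]1CC(=N[C@H](C)c2ccccc2)[C@](C)(CCC(=O)CC)C[C@@H]1O
F4 | step 3 | (2R,4S,5R)-4-hydroxy-2-methyl-2-(3-oxopentyl)-5-(prop-1-en-2-yl)cyclohexan-1-one | C=C(C)[C@H]1CC(=O)[C@](C)(CCC(=O)CC)C[C@@H]1O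
F5 | step 3 | (4aR,6S,7R)-6,8a-dihydroxy-1,4a-dimethyl-7-(prop-1-en-2-yl)octahydronaphthalen-2(1H)-one (C1 and C8a not defined) | C=C(C)[C@H]1CC2(O)C(C)C(=O)CC[C@]2(C)C[C@@H]1O
F6 | step 3 | (4aR,6S,7R)-6-hydroxy-1,4a-dimethyl-7-(prop-1-en-2-yl)-4,4a,5,6,7,8-hexahydronaphthalen-2(3H)-one (8α-hydroxy-α-cyperone) | C=C(C)[C@H]1CC2=C(C)C(=O)CC[C@]2(C)C[C@@H]1O
F7 | step 3 | (4aR,7R)-1,4a-dimethyl-7-(prop-1-en-2-yl)-4,4a,7,8-tetrahydronaphthalene-2,6(3H,5H)-dione | C=C(C)[C@H]1CC2=C(C)C(=O)CC[C@]2(C)CC1=O
F0 | step 5 | none | none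
F8 | step 7 | (7R,8R,10R)-8-acetoxy-12-chloroeudesma-4,11(13)-dien-3-one | C=C(CCl)[C@H]1CC2=C(C)C(=O)CC[C@]2(C)C[C@H]1OC(C)=O
F9 | step 7 | (7R,8R,10R)-8-acetoxy-3-oxoeudesma-4,11(13)-dien-12-al | C=C(C=O)[C@H]1CC2=C(C)C(=O)CC[C@]2(C)C[C@H]1OC(C)=O
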